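**Plan**

- Target: (3-methylidene-2,3-dihydro-1-benzoxepin-7-yl)methyl octadecanoate, numbered O1, C2H2, C3(=CH2), C4H=C5H, arene C5a to C9a, acyloxymethyl on C7. The retrosynthesis cuts the ester C–O bond (back to a C7 benzylic alcohol, then a C7 methyl ester), then two bonds of the oxepine ring, C3–C4 and C5–C5a, then the aryl O–C2 ether bond.
- Enabling feature: in the seven-membered oxepine ring the cis-vinylene C4=C5 lies between two sp2 carbons, arene carbon C5a and methylidene-bearing C3. It can therefore be excised as a two-carbon cis-dimetallated linchpin, and both flanks become C(sp2)–halogen bonds of one simple ether (aryl bromide at C5a, 2-iodoallyl unit at C3).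
- Forward order: O-alkylation joins the bought arene to the 2-iodoallyl unit. One palladium-catalysed operation then inserts the vinylene by a formal (5+2) two-fold Stille annulation: C3–C4 forms first between the two molecules, and the aryl–alkenyl bond C5–C5a closes the only new ring. Ester reduction and stearoylation finish the side chain.
- Stereochemistry: there is no stereocentre. The Z geometry of C4=C5 is carried with retention from (Z)-1,2-bis(trimethylstannyl)ethene, which is set by syn distannation of acetylene. The exocyclic methylene is present from the start and sees neither base nor metal hydride during ring formation.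

Key step: step 4

**Route**

Step 1
Reactants: 1 prop-2-yn-1-ol
Product: 2 2-iodoprop-2-en-1-ol
Conditions: NaI (1.2 equiv), Me3SiCl (1.2 equiv), H2O (0.6 equiv), MeCN, 0 °C to rt
Reagents that add atoms: sodium iodide [Na+].[I-]
Why: Hydrogen iodide generated in the flask should add across the terminal alkyne in the Markovnikov sense (hydroiodination of an alkyne), placing iodine on the internal carbon.

Step 2
Reactants: 2 2-iodoprop-2-en-1-ol; 3 methyl 3-bromo-4-hydroxybenzoate
Product: 4 methyl 3-bromo-4-[(2-iodoprop-2-en-1-yl)oxy]benzoate
Conditions: PPh3, diisopropyl azodicarboxylate, THF, 0 °C to rt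
Reagents that add atoms: none
Why: In this Mitsunobu etherification the acidic ortho-bromo, para-ester phenol is a good pronucleophile for the activated primary allylic alcohol, and SN2 and SN2' attack give the same ether because the 2-iodoallyl unit has two equivalent CH2 termini.

Step 3
Reactants: 5 acetylene; 6 hexamethylditin
Product: 7 (Z)-1,2-bis(trimethylstannyl)ethene
Conditions: Pd(PPh3)4 (2 mol %), acetylene (1 atm), 1,4-dioxane, 60 °C
Reagents that add atoms: none
Why: Palladium-catalysed distannation of an alkyne (oxidative addition of the Sn–Sn bond, syn insertion of the alkyne, reductive elimination) should deliver both tin groups to the same face and so fix the Z geometry.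

Step 4
Reactants: 4 methyl 3-bromo-4-[(2-iodoprop-2-en-1-yl)oxy]benzoate; 7 (Z)-1,2-bis(trimethylstannyl)ethene
Product: 9 methyl 3-methylidene-2,3-dihydro-1-benzoxepine-7-carboxylate, via Z-dienylstannane 8 (not isolated)
Conditions: 7 (1.1 equiv), Pd(PPh3)4 (10 mol %), CuI (20 mol %), degassed DMF (0.01 M), 40 °C then 80 °C
Reagents that add atoms: none
Why: Zerovalent palladium should insert first into the alkenyl C–I bond of 4, well ahead of the hindered, electron-rich ortho-alkoxy aryl C–Br bond, and Stille transmetalation with one tin of 7 followed by reductive elimination gives the Z-dienylstannane 8 with C3–C4 in place; oxidative addition into the aryl C–Br bond of 8, intramolecular tin-to-palladium transfer of C5 and reductive elimination then form the aryl–alkenyl bond C5–C5a. The closest known reaction type is the two-fold Stille "stitching" annulation of a dihalide with cis-1,2-bis(trimethylstannyl)ethene, known for closing cyclic cis-enediynes and benzo-fused rings. The seven-membered oxepine ring closes by C(sp2)–C(sp2) reductive elimination from an eight-membered diorganopalladium ring, which amounts to a formal (5+2) union of the five-atom unit C5a–C9a–O1–C2–C3 with the two-carbon vinylene. No stereocentre is formed; the cis geometry of C4=C5 that the ring demands is supplied by 7, because both Stille couplings proceed with retention at the alkenyl carbon. The step needs site selectivity (alkenyl iodide before aryl bromide, secured by the halogen difference), ring closure over oligomerisation (secured by high dilution and by the cis geometry that holds the C5–Sn bond next to the aryl–palladium centre), and an untouched exocyclic methylene (secured because the cycle involves no base and no palladium hydride).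

Step 5
Reactants: 9 methyl 3-methylidene-2,3-dihydro-1-benzoxepine-7-carboxylate
Product: 10 (3-methylidene-2,3-dihydro-1-benzoxepin-7-yl)methanol
Conditions: i-Bu2AlH (2.5 equiv), CH2Cl2, −78 °C to 0 °C; aqueous potassium sodium tartrate (KNaC4H4O6) work-up
Reagents that add atoms: none
Why: Diisobutylaluminium hydride reduction of an aryl ester to the benzylic alcohol should proceed at low temperature without touching the unactivated cross-conjugated diene or the allylic aryl ether.

Step 6
Reactants: 10 (3-methylidene-2,3-dihydro-1-benzoxepin-7-yl)methanol; 11 octadecanoyl chloride (stearoyl chloride)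
Product: 12 (3-methylidene-2,3-dihydro-1-benzoxepin-7-yl)methyl octadecanoate
Conditions: Et3N (1.5 equiv), DMAP (5 mol %), CH2Cl2, 0 °C to rt
Reagents that add atoms: none
Why: DMAP-catalysed acylation of a primary benzylic alcohol by an acid chloride should be fast, and triethylamine buffers the hydrogen chloride so that neither the electron-rich benzylic C–O bond nor the exocyclic diene is ionised or isomerised.

**Compound list**

1 | prop-2-yn-1-ol | C#CCO | starting material
2 | 2-iodoprop-2-en-1-ol | C=C(I)CO | intermediate
3 | methyl 3-bromo-4-hydroxybenzoate | COC(=O)c1ccc(O)c(Br)c1 | starting material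
4 | methyl 3-bromo-4-[(2-iodoprop-2-en-1-yl)oxy]benzoate | COC(=O)c1ccc(OCC(I)=C)c(Br)c1 | intermediate
5 | acetylene (ethyne) | C#C | starting material
6 | hexamethylditin | C[Sn](C)(C)[Sn](C)(C)C | starting material
7 | (Z)-1,2-bis(trimethylstannyl)ethene | C[Sn](C)(C)/C=C\[Sn](C)(C)C | intermediate
8 | methyl 3-bromo-4-{[(3Z)-2-methylidene-4-(trimethylstannyl)but-3-en-1-yl]oxy}benzoate (Z-dienylstannane, not isolated) | COC(=O)c1ccc(OCC(=C)/C=C\[Sn](C)(C)C)c(Br)c1 | intermediate
9 | methyl 3-methylidene-2,3-dihydro-1-benzoxepine-7-carboxylate | C=C1C=Cc2cc(C(=O)OC)ccc2OC1 | intermediate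
10 | (3-methylidene-2,3-dihydro-1-benzoxepin-7-yl)methanol | C=C1C=Cc2cc(CO)ccc2OC1 | intermediate
11 | octadecanoyl chloride (stearoyl chloride) | CCCCCCCCCCCCCCCCCC(=O)Cl | starting material
12 | (3-methylidene-2,3-dihydro-1-benzoxepin-7-yl)methyl octadecanoate | C=C1C=Cc2cc(COC(=O)CCCCCCCCCCCCCCCCC)ccc2OC1 | target

**Summary**

Total step count: 6. Longest linear sequence: 5 steps (steps 1, 2, 4, 5, 6); step 3 prepares the linchpin 7 in a side branch.

**Steps most likely to fail, with fallbacks**

Step 4. The stannane formed after the first coupling may couple with a second molecule of alkenyl iodide instead of cyclising (oligomerisation). It may also lose tin by protodestannylation before the slower oxidative addition into the aryl bromide, or the allylic aryl ether may be ionised by zerovalent palladium and intercepted by a stannane. The fallback sets out from 3 and comes back to the route at 9; it closes the ring by olefin metathesis at C4=C5 and installs the methylene last.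
- Suzuki–Miyaura vinylation of 3 with potassium vinyltrifluoroborate (PdCl2(dppf), Et3N, n-PrOH, 80 °C) should give methyl 3-ethenyl-4-hydroxybenzoate F1.
- Opening of 2-vinyloxirane at its terminal carbon by the phenoxide (K2CO3, DMF, 60 °C) should give racemic methyl 3-ethenyl-4-[(2-hydroxybut-3-en-1-yl)oxy]benzoate F2, whose carbinol centre is later oxidised away.
- Ring-closing metathesis with the second-generation Grubbs catalyst (CH2Cl2, 40 °C) can only close the seven-membered ring and should give methyl 3-hydroxy-2,3-dihydro-1-benzoxepine-7-carboxylate F3.
- MnO2 oxidation of the allylic alcohol (CH2Cl2, rt) should give methyl 3-oxo-2,3-dihydro-1-benzoxepine-7-carboxylate F4.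
- Wittig methylenation of the ketone (Ph3P=CH2 from Ph3PCH3Br and KN(SiMe3)2, THF, −78 to 0 °C), which is faster than attack on the ester, should give 9.

Step 5. The aluminium hydride may hydroaluminate the diene or move the exocyclic double bond into the ring, and the Lewis-acidic aluminium alkoxide may ionise the allylic aryl ether or the electron-rich benzylic position on work-up. The fallback sets out from 4 and comes back to the route at 12; it moves reduction and acylation ahead of ring formation so that the diene never meets a hydride.
- i-Bu2AlH reduction of 4 (CH2Cl2, −78 °C) should give {3-bromo-4-[(2-iodoprop-2-en-1-yl)oxy]phenyl}methanol F5.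
- Acylation with 11 (Et3N, DMAP, CH2Cl2, 0 °C) should give {3-bromo-4-[(2-iodoprop-2-en-1-yl)oxy]phenyl}methyl octadecanoate F6.
- The annulation with 7 under the conditions of step 4 should then pass through {3-bromo-4-{[(3Z)-2-methylidene-4-(trimethylstannyl)but-3-en-1-yl]oxy}phenyl}methyl octadecanoate F7, formed in the flask, and close the ring to give 12 directly.

Step 2. The hindered ortho-bromophenol may attack the oxyphosphonium intermediate slowly, so that alkylation of the reduced azodicarboxylate or elimination of the activated alcohol takes over. The fallback sets out from 2 and comes back to the route at 4; it replaces redox activation by a sulfonate displacement.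
- Mesylation of 2 (MeSO2Cl, Et3N, CH2Cl2, 0 °C) should give 2-iodoprop-2-en-1-yl methanesulfonate F8.
- Williamson alkylation of 3 with this sulfonate (K2CO3, DMF, rt to 50 °C) should give 4.

**Further compounds**

F1 | step 4 | methyl 3-ethenyl-4-hydroxybenzoate | COC(=O)c1ccc(O)c(C=C)c1
F2 | step 4 | methyl 3-ethenyl-4-[(2-hydroxybut-3-en-1-yl)oxy]benzoate (racemic) | COC(=O)c1ccc(OCC(O)C=C)c(C=C)c1
F3 | step 4 | methyl 3-hydroxy-2,3-dihydro-1-benzoxepine-7-carboxylate (racemic) | COC(=O)c1ccc2OCC(O)C=Cc2c1
F4 | step 4 | methyl 3-oxo-2,3-dihydro-1-benzoxepine-7-carboxylate | COC(=O)c1ccc2OCC(=O)C=Cc2c1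
F5 | step 5 | {3-bromo-4-[(2-iodoprop-2-en-1-yl)oxy]phenyl}methanol | OCc1ccc(OCC(I)=C)c(Br)c1
F6 | step 5 | {3-bromo-4-[(2-iodoprop-2-en-1-yl)oxy]phenyl}methyl octadecanoate | CCCCCCCCCCCCCCCCCC(=O)OCc1ccc(OCC(I)=C)c(Br)c1
F7 | step 5 | {3-bromo-4-{[(3Z)-2-methylidene-4-(trimethylstannyl)but-3-en-1-yl]oxy}phenyl}methyl octadecanoate | CCCCCCCCCCCCCCCCCC(=O)OCc1ccc(OCC(=C)/C=C\[Sn](C)(C)C)c(Br)c1
F8 | step 2 | 2-iodoprop-2-en-1-yl methanesulfonate | C=C(I)COS(C)(=O)=O
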